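# Proposed total synthesis of CNP0186856.0 (19) by Effenberger-type construction of ring A

## The problem

Target 19 is two hexasubstituted benzene rings joined by one methylene carbon. Ring A is a phloroglucinol with an isobutyryl group on C1', the bridge on C3' and a methyl group on C5'. Ring B is the arene of a 5,7-dihydroxy-2,2,6-trimethylchroman-4-one that carries the bridge on C8. There is no stereocentre, so the whole difficulty is placement: on each ring three oxygens alternate with three different carbon substituents. On ring B the decisive point is which of the two oxygens ortho to the acyl-bearing carbon closes the pyranone, because this alone puts the methyl group on C6 rather than C8. A 5-hydroxychromanone of this type can open by retro-oxa-Michael reaction and reclose through the other ortho oxygen under acid or base, so O5 has to stay capped until the end. The methylene link between two electron-rich rings is prone to acid-induced cleavage, and the free pentaphenol is sensitive to air and base, so the closing operations must be neutral. The feature that opens the molecule lies in ring A: C3'(bridge)–C4'(OH)–C5'(methyl) is the α-carbon, carbonyl carbon and α'-carbon of an ethyl ketone whose other α-carbon already bears the CH2 attached to C8. The remaining atoms C6'–C1'–C2' (two C–OH flanking a C–H) have the oxidation pattern of a malonyl unit.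

## Retrosynthesis

**19 to 18.** The last cut is through the two benzylic C–O bonds on O5 and O7. Ring B phenols must be masked while ring A is built with an acid chloride, and the mask on O5 also stops the pyranone from reclosing onto O5. Benzyl is the one common phenol mask removed under neutral conditions; methyl ethers would need a boron trihalide, which endangers the bridge and the tertiary O1–C2 ether. Compound 18 is no simpler in skeleton, but its ring B is locked. The forward hydrogenolysis must leave two aryl ketones and the diarylmethane untouched.

**18 to 15 and nitrile 16.** The C1'–acyl bond is cut. C1' is the only aromatic C–H in 15 and sits between two free hydroxyls, so there is no regiochemical question. The acyl group must follow ring construction because C1' originates from the malonyl CH2. A nitrile under Hoesch conditions is preferred to an acid chloride with a strong Lewis acid, which would strip the O5 benzyl group beside the chromanone carbonyl and could cleave the bridge. Compound 15 lacks the branched acyl group; the forward step must acylate carbon, once.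

**15 to ketone 13 and malonyl dichloride 14 (key disconnection).** The C2'–C3' and C5'–C6' bonds are cut, which dismantles ring A completely. Against the neighbouring cut at the bridge, which would join two finished aromatic rings, this one derives all three ring A oxygens and its whole substitution pattern from an open-chain ketone and a three-carbon diacid chloride. The pattern cannot come out wrong: the ketone carbonyl must become C4' and its two α-carbons C3' and C5'. Compound 13 has a single aromatic ring, and the three ring A phenols never need protection. The forward reaction must acylate twice at carbon, close at carbon rather than oxygen, and engage the dialkyl ketone rather than the chromanone carbonyl.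

**13 to iodide 11 and alkenol 12; 11 to 10.** The C8–CH2 bond is cut. A Heck reaction with an allylic alcohol delivers the saturated ketone directly at the right oxidation level. Adding the C8–H of 10 to the corresponding enone under acid would save the halogenation, but it asks an acyl-deactivated, doubly flanked position to act as nucleophile; the iodide route is taken for certainty. C8 is the only free ring position of 10, so iodination is unambiguous. The forward coupling needs oxidative addition at a di-ortho-substituted iodide and β-hydride elimination toward the carbinol.

**10 to acetophenone 8 and acetone 9; 8 to phenol 5 and acetonitrile 6.** First O1–C2 and C2–C3 are cut (Kabbe condensation), then the aryl–acetyl bond (Hoesch acylation). Amine-mediated condensation leaves benzyl ethers alone, whereas the one-step annulation of a phenol with an unsaturated acid in hot sulfonic acid would not. Compound 8 has a single free hydroxyl, so O1 is fixed. Phenol 5 is symmetric: both positions ortho to its hydroxyl are equivalent and the para position carries the methyl group, so only one ketone can form. Because the free oxygen of 5 is para to the methyl group, the methyl ends up on C6.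

**5 to 3, 2 and aldehyde 1.** Phenol 5 needs a free hydroxyl para to the methyl group and benzyl ethers on the two flanking oxygens. Partial benzylation of a methylated triol would not discriminate. An oxidative route that turns a formyl group para to the methyl into the hydroxyl (Dakin type) would require migration of an aryl group whose alkoxy groups are both meta, which is unfavourable. Instead the methyl group is made from the formyl carbon of commercial 1. Its 4-hydroxyl is the most acidic and the only unchelated one, so it takes a sulfonate selectively; the two chelated hydroxyls are then benzylated. One Wolff–Kishner operation then reduces the aldehyde and unmasks the phenol.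

## Roads not taken

**Alternative 1:** The cut is at the chromanone carbonyl carbon (C4a–C4 and C3–C4), on a diarylmethane that is already complete. In the forward sense the hexasubstituted aryl iodide A2, a one-carbon carbonyl source and the alkenylboronate A3 would be joined in a carbonylative Suzuki–Miyaura coupling (Pd(OAc)2, bulky trialkylphosphine) to give enone A1. Acetal removal at O8a, oxa-Michael closure and hydrogenolysis would follow.
- Merits: the plan is convergent, the isobutyryl group is in place before the rings are joined, and the single acetal-protected oxygen defines the ring-closing oxygen without reliance on symmetry. In convergence and in that last respect it is better than the chosen plan.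
- Weak points: the iodide is flanked by two alkoxy groups on a very electron-rich ring, where direct coupling without carbonyl insertion and loss of iodide are the usual leaks. Five phenols must be differentiated (four benzyl ethers and one acetal), so both monomers need individual protection before the bridge is made. A1 must also survive acidic acetal cleavage beside a bridge that dislikes acid.
- Comparison: the chosen plan is linear, but ring A needs no protecting group, there are only two benzyl ethers overall, and no transition-metal step takes place on a hexasubstituted ring.

**Alternative 2:** The cut is at two aryl C–O bonds, C6'–O and C5–O. The dideoxy triacetate A5 would be hydroxylated twice in one operation, each time ortho to a ketone, with [RuCl2(p-cymene)]2 and a hypervalent iodine bis(trifluoroacetate), giving A4; acetate removal would finish.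
- Merits: both rings travel at the less oxidizable resorcinol level. While C5 is still C–H the chromanone has only one ortho oxygen, so the pyranone cannot reclose the wrong way; this is cleaner than any route that carries O5.
- Weak points: each site is the last C–H of its ring and lies next to a methyl group, the isobutyryl group is twisted by its ortho substituents, and two metalations must succeed in one molecule. The new phenols are more easily oxidized than the substrate, so over-oxidation to quinones and oxidation of the doubly benzylic bridge are to be expected, and acetates can migrate to the new hydroxyls. A5 itself still requires a regiocontrolled diarylmethane synthesis, so it is not simpler.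
- Comparison: the chosen plan brings every oxygen in with its building blocks (aldehyde 1 and dichloride 14) and needs no oxidation in the presence of the electron-rich rings.

**Alternative 3:** The cut runs through the benzene ring of the chromanone (C4a–C8a and C5–C6, with C8–C8a from the electrocyclization). Cyclobutenone A7, which carries the ring A benzyl group on its sp3 carbon, would be heated with ethoxyethyne A8; the pericyclic cascade of a Danheiser benzannulation would give phenol A6.
- Merits: the ring B pattern is dictated by the cascade, and its three oxygens emerge differentiated (free hydroxyl on C8a, ethyl ether on C5, silyl ether on C7). In this respect it equals or betters the chosen plan, which relies on the symmetry of phenol 5.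
- Weak points: C4a arrives as C–H, so the whole pyranone (acylation and oxa-Michael closure) remains to be built on a benzyl-protected diarylmethane. The ethyl ether on C5 must be cleaved at the end by a boron halide, a Lewis acid step on the finished bridge. A7 is a thermally sensitive multistep intermediate.
- Comparison: the chosen plan builds ring A rather than ring B de novo, from much simpler partners, and ends with a neutral hydrogenolysis.

Key step: step 8

Assumption: 19 has no stereocentre; pent-1-en-3-ol 12 is used as the racemate because its carbinol carbon becomes a carbonyl carbon.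

## Route

Step 1
Reactants: 1 2,4,6-trihydroxybenzaldehyde
Product: 2 4-formyl-3,5-dihydroxyphenyl 4-methylbenzenesulfonate
Conditions: TsCl (1.0 equiv), K2CO3 (1.1 equiv), acetone, 0 °C to rt
Reagents that add atoms: 4-methylbenzenesulfonyl chloride, Cc1ccc(S(=O)(=O)Cl)cc1
Why: Selective O-sulfonylation; the 4-hydroxyl, para to the formyl group, is the most acidic and the only one not held in a hydrogen bond to the carbonyl, so one equivalent of sulfonyl chloride should react there and leave the two chelated ortho hydroxyls free.

Step 2
Reactants: 2 4-formyl-3,5-dihydroxyphenyl 4-methylbenzenesulfonate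
Product: 3 3,5-bis(benzyloxy)-4-formylphenyl 4-methylbenzenesulfonate
Conditions: BnBr (2.5 equiv), K2CO3 (3 equiv), DMF, 60 °C
Reagents that add atoms: benzyl bromide, BrCc1ccccc1
Why: Williamson ether synthesis; the two chelated hydroxyls are alkylated in warm DMF, while the aryl sulfonate is inert to carbonate and marks the oxygen that will later close the pyranone.

Step 3
Reactants: 3 3,5-bis(benzyloxy)-4-formylphenyl 4-methylbenzenesulfonate
Product: 5 3,5-bis(benzyloxy)-4-methylphenol, via tosyloxy hydrazone 4 (not isolated)
Conditions: N2H4·H2O (5 equiv), diethylene glycol, 110 °C; then KOH (5 equiv), 195 °C; aq. HCl work-up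
Reagents that add atoms: none
Why: Wolff–Kishner reduction in the Huang–Minlon form turns the formyl group into the future C6 methyl via hydrazone 4, and the hot hydroxide cleaves the aryl sulfonate at sulfur in the same pot; benzyl aryl ethers are stable to these basic conditions, and the hydrazone is formed with excess hydrazine before the base is added so that sulfonyl transfer does not intercept the aldehyde.

Step 4
Reactants: 5 3,5-bis(benzyloxy)-4-methylphenol; 6 acetonitrile
Product: 8 1-[2,4-bis(benzyloxy)-6-hydroxy-3-methylphenyl]ethan-1-one, via ketiminium chloride 7 (not isolated)
Conditions: 6 (3 equiv), ZnCl2 (1.0 equiv), HCl (g), Et2O, 0 °C; then H2O, 90 °C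
Reagents that add atoms: water, O
Why: Hoesch acylation; the nitrilium species from 6 attacks the carbon ortho to the free hydroxyl of this phloroglucinol diether, the two ortho positions being equivalent and the para position blocked by methyl, so a single ketiminium salt 7 should form and hydrolyse to 8; the iminium group deactivates the ring against a second acylation, and HCl in cold ether is mild enough for aryl benzyl ethers.

Step 5
Reactants: 8 1-[2,4-bis(benzyloxy)-6-hydroxy-3-methylphenyl]ethan-1-one; 9 acetone
Product: 10 5,7-bis(benzyloxy)-2,2,6-trimethylchroman-4-one
Conditions: 9 (10 equiv), pyrrolidine (1 equiv), EtOH, 70 °C (sealed vessel)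
Reagents that add atoms: none
Why: Kabbe chromanone synthesis; amine-mediated aldol condensation of the acetyl group with acetone is followed by 6-endo oxa-Michael closure of the ortho phenol, and since 8 has a single free hydroxyl, O1 can only be the oxygen para to the methyl group, which places the methyl on C6 and leaves C8–H.

Step 6
Reactants: 10 5,7-bis(benzyloxy)-2,2,6-trimethylchroman-4-one
Product: 11 5,7-bis(benzyloxy)-8-iodo-2,2,6-trimethylchroman-4-one
Conditions: NIS (1.1 equiv), TFA (10 mol %), MeCN, 0 °C to rt, dark
Reagents that add atoms: N-iodosuccinimide, O=C1CCC(=O)N1I
Why: Electrophilic aromatic iodination; C8 is the only unsubstituted ring carbon and is ortho to O1 and O7 and para to O5, so it should react well ahead of the ketone α-position.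

Step 7
Reactants: 11 5,7-bis(benzyloxy)-8-iodo-2,2,6-trimethylchroman-4-one; 12 pent-1-en-3-ol (racemic)
Product: 13 1-[5,7-bis(benzyloxy)-2,2,6-trimethyl-4-oxochroman-8-yl]pentan-3-one
Conditions: 12 (2 equiv), Pd(OAc)2 (10 mol %), Bu4NCl (1 equiv), NaHCO3 (2.5 equiv), DMF, 70 °C
Reagents that add atoms: none
Why: Mizoroki–Heck arylation of an allylic alcohol under ligand-free Jeffery conditions; the aryl group adds to the terminal alkene carbon and β-hydride elimination toward the carbinol carbon gives an enol that tautomerizes to the saturated ketone, so the 3-oxopentyl chain arrives at the ketone oxidation level in one operation and the carbinol stereocentre of 12 disappears.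

Step 8
Reactants: 13 1-[5,7-bis(benzyloxy)-2,2,6-trimethyl-4-oxochroman-8-yl]pentan-3-one; 14 malonyl dichloride
Product: 15 5,7-bis(benzyloxy)-2,2,6-trimethyl-8-[(2,4,6-trihydroxy-3-methylphenyl)methyl]chroman-4-one
Conditions: 14 (1.1 equiv), CH2Cl2, 0 °C to 40 °C, slow N2 sweep to remove HCl
Reagents that add atoms: none
Why: This is the Effenberger annulation, the acid-promoted (3+3) condensation of an open-chain dialkyl ketone bearing a methylene on each side of the carbonyl with malonyl dichloride to give a 2,4-dialkylphloroglucinol; its cyclic counterpart converts cyclohexanone enol derivatives into bicyclo[3.3.1]nonane-2,4,9-triones. The enol of the pentan-3-one unit is C-acylated by 14 (or by chlorocarbonylketene formed from it by loss of HCl), giving a 1,3-diketone that still carries an acid chloride. Enolization toward the second methylene and intramolecular C-acylation then close ring A in a 6-(enolendo)-exo-trig mode, and the cyclohexane-1,3,5-trione tautomerizes to the phloroglucinol. The bonds formed are C2'–C3' and C5'–C6'; because both α-carbons of 13 enter the ring, it does not matter which is acylated first, and the ketone carbonyl must become C4'–OH between the bridge carbon and the methyl carbon, so the substitution pattern is fixed by the substrate. No stereocentre is created. The step needs C- rather than O-acylation in the closure (the O-path leads to a 4-hydroxy-2-pyrone); this is favoured because both α-positions are unhindered methylenes and only the carbocycle can aromatize. It also needs the chain ketone to react in preference to the chromanone carbonyl, which is a vinylogous ester conjugated to three ring oxygens and flanked by the quaternary C2, and so should enolize and acylate far more slowly. Both ring B phenols are capped as benzyl ethers, and only a slight excess of 14 is used so that the free triol product is not acylated further.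

Step 9
Reactants: 15 5,7-bis(benzyloxy)-2,2,6-trimethyl-8-[(2,4,6-trihydroxy-3-methylphenyl)methyl]chroman-4-one; 16 2-methylpropanenitrile
Product: 18 5,7-bis(benzyloxy)-2,2,6-trimethyl-8-{[2,4,6-trihydroxy-3-methyl-5-(2-methylpropanoyl)phenyl]methyl}chroman-4-one, via ketiminium chloride 17 (not isolated)
Conditions: 16 (5 equiv), ZnCl2 (1.5 equiv), HCl (g), Et2O, 0 °C; then H2O, 80 °C
Reagents that add atoms: water, O
Why: Hoesch acylation of a free phloroglucinol; C1' is the only aromatic C–H in the molecule and lies between two hydroxyls, so C-acylation by the nitrilium species from 16 should give ketiminium salt 17 regiospecifically and hydrolysis then gives the ketone; no strong Lewis acid is present that could cleave the O5 benzyl ether or the methylene bridge, and the benzylated ring B cannot open and reclose.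

Step 10
Reactants: 18 5,7-bis(benzyloxy)-2,2,6-trimethyl-8-{[2,4,6-trihydroxy-3-methyl-5-(2-methylpropanoyl)phenyl]methyl}chroman-4-one
Product: 19 5,7-dihydroxy-2,2,6-trimethyl-8-{[2,4,6-trihydroxy-3-methyl-5-(2-methylpropanoyl)phenyl]methyl}chroman-4-one (CNP0186856.0)
Conditions: H2 (1 atm), 10% Pd/C, EtOAc, rt
Reagents that add atoms: none
Why: Hydrogenolysis of the two aryl benzyl ethers over Pd/C under neutral conditions; the hydrogen-bonded aryl ketones and the diarylmethane should not be reduced at atmospheric pressure, and no acid or base is present that could isomerize the 5-hydroxychromanone or cleave the bridge.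

## Compound list

1 | 2,4,6-trihydroxybenzaldehyde | O=Cc1c(O)cc(O)cc1O | starting material
2 | 4-formyl-3,5-dihydroxyphenyl 4-methylbenzenesulfonate | O=Cc1c(O)cc(OS(=O)(=O)c2ccc(C)cc2)cc1O | intermediate
3 | 3,5-bis(benzyloxy)-4-formylphenyl 4-methylbenzenesulfonate | O=Cc1c(OCc2ccccc2)cc(OS(=O)(=O)c2ccc(C)cc2)cc1OCc1ccccc1 | intermediate
4 | 3,5-bis(benzyloxy)-4-[(E)-hydrazinylidenemethyl]phenyl 4-methylbenzenesulfonate | N/N=C/c1c(OCc2ccccc2)cc(OS(=O)(=O)c2ccc(C)cc2)cc1OCc1ccccc1 | intermediate
5 | 3,5-bis(benzyloxy)-4-methylphenol | Cc1c(OCc2ccccc2)cc(O)cc1OCc1ccccc1 | intermediate
6 | acetonitrile | CC#N | starting material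
7 | 1-[2,4-bis(benzyloxy)-6-hydroxy-3-methylphenyl]ethan-1-iminium chloride | CC(=[NH2+])c1c(O)cc(OCc2ccccc2)c(C)c1OCc1ccccc1.[Cl-] | intermediate
8 | 1-[2,4-bis(benzyloxy)-6-hydroxy-3-methylphenyl]ethan-1-one | CC(=O)c1c(O)cc(OCc2ccccc2)c(C)c1OCc1ccccc1 | intermediate
9 | acetone | CC(C)=O | starting material
10 | 5,7-bis(benzyloxy)-2,2,6-trimethylchroman-4-one | Cc1c(OCc2ccccc2)cc2OC(C)(C)CC(=O)c2c1OCc1ccccc1 | intermediate
11 | 5,7-bis(benzyloxy)-8-iodo-2,2,6-trimethylchroman-4-one | Cc1c(OCc2ccccc2)c(I)c2OC(C)(C)CC(=O)c2c1OCc1ccccc1 | intermediate
12 | pent-1-en-3-ol (racemic) | CCC(O)C=C | starting material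
13 | 1-[5,7-bis(benzyloxy)-2,2,6-trimethyl-4-oxochroman-8-yl]pentan-3-one | CCC(=O)CCc1c(OCc2ccccc2)c(C)c(OCc2ccccc2)c2c1OC(C)(C)CC2=O | intermediate
14 | malonyl dichloride (propanedioyl dichloride) | O=C(Cl)CC(Cl)=O | starting material
15 | 5,7-bis(benzyloxy)-2,2,6-trimethyl-8-[(2,4,6-trihydroxy-3-methylphenyl)methyl]chroman-4-one | Cc1c(O)cc(O)c(Cc2c(OCc3ccccc3)c(C)c(OCc3ccccc3)c3c2OC(C)(C)CC3=O)c1O | intermediate
16 | 2-methylpropanenitrile (isobutyronitrile) | CC(C)C#N | starting material
17 | 1-{3-[(5,7-bis(benzyloxy)-2,2,6-trimethyl-4-oxochroman-8-yl)methyl]-2,4,6-trihydroxy-5-methylphenyl}-2-methylpropan-1-iminium chloride | CC(C)C(=[NH2+])c1c(O)c(C)c(O)c(Cc2c(OCc3ccccc3)c(C)c(OCc3ccccc3)c3c2OC(C)(C)CC3=O)c1O.[Cl-] | intermediate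
18 | 5,7-bis(benzyloxy)-2,2,6-trimethyl-8-{[2,4,6-trihydroxy-3-methyl-5-(2-methylpropanoyl)phenyl]methyl}chroman-4-one | CC(C)C(=O)c1c(O)c(C)c(O)c(Cc2c(OCc3ccccc3)c(C)c(OCc3ccccc3)c3c2OC(C)(C)CC3=O)c1O | intermediate
19 | 5,7-dihydroxy-2,2,6-trimethyl-8-{[2,4,6-trihydroxy-3-methyl-5-(2-methylpropanoyl)phenyl]methyl}chroman-4-one (CNP0186856.0, achiral) | Cc1c(O)c(Cc2c(O)c(C)c(O)c3c2OC(C)(C)CC3=O)c(O)c(C(=O)C(C)C)c1O | target

## Step count and least certain steps

Total step count: 10. Longest linear sequence: 10 steps (1 to 19).

**Step 8 (key step).**
- What may go wrong: ring closure through the enol oxygen instead of the α'-carbon would give a 4-hydroxy-2-pyrone, because the enol lying between the two carbonyls of the first intermediate is the more populated one. Acylation could also start at C3 of the chromanone. The triol product could be acylated further by remaining dichloride, and benzyl groups could slowly be lost to the HCl that is released.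
- Fallback (sets out from 11, returns at 15): Stille coupling of 11 with (tributylstannyl)methanol under Pd(PPh3)4 in dioxane would give 5,7-bis(benzyloxy)-8-(hydroxymethyl)-2,2,6-trimethylchroman-4-one F1. This doubly ortho-oxygenated benzylic alcohol ionizes under catalytic p-toluenesulfonic acid and would alkylate an excess of 2-methylbenzene-1,3,5-triol, whose two free ring positions are equivalent, to give 15. This gives up the annulation and takes ring A from an aromatic building block.

**Step 9.**
- What may go wrong: C-acylation at the hindered C1' may be slow, and the hot aqueous hydrolysis of the ketiminium salt could cause partial loss of benzyl groups or acid-induced cleavage of the methylene bridge.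
- Fallback (sets out from 15, returns at 19): hydrogenolysis of 15 (H2, Pd/C) would give the pentaphenol 5,7-dihydroxy-2,2,6-trimethyl-8-[(2,4,6-trihydroxy-3-methylphenyl)methyl]chroman-4-one F2, in which C1' is still the only aromatic C–H. Friedel–Crafts acylation with isobutyryl chloride and AlCl3 in nitrobenzene/CH2Cl2, the classical entry to acylphloroglucinols, followed by mild methanolysis of any aryl esters, would then give 19 directly. This exposes the free 5-hydroxychromanone and the bridge to a strong Lewis acid, which is why it is only the second choice.

**Step 7.**
- What may go wrong: carbopalladation by the di-ortho-substituted, electron-rich aryl–palladium species may be slow, so that reductive loss of iodine competes. β-Hydride elimination away from the carbinol carbon would give an aryl allylic alcohol instead of the ketone.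
- Fallback (sets out from 11, returns at 13): Mizoroki–Heck reaction of 11 with pent-1-en-3-one (Pd(OAc)2, P(o-tol)3, Et3N, DMF), a more reactive acceptor with only one direction of elimination, would give (E)-1-[5,7-bis(benzyloxy)-2,2,6-trimethyl-4-oxochroman-8-yl]pent-1-en-3-one F3. Conjugate reduction with [(Ph3P)CuH]6 would then give 13 without touching the benzyl ethers.

**Step 4.**
- What may go wrong: the nitrilium species may be captured at the phenol oxygen (imidate formation), or the ZnCl2/HCl medium may partly debenzylate this very electron-rich diether.
- Fallback (sets out from 5, returns at 8): ortho-formylation of 5 with MgCl2, Et3N and paraformaldehyde would give 2,4-bis(benzyloxy)-6-hydroxy-3-methylbenzaldehyde F4. Addition of excess MeMgBr would give racemic 3,5-bis(benzyloxy)-2-(1-hydroxyethyl)-4-methylphenol F5, and MnO2 oxidation of the benzylic alcohol would give 8. All three operations are basic or neutral.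

## Further compounds

F1 | step 8 | 5,7-bis(benzyloxy)-8-(hydroxymethyl)-2,2,6-trimethylchroman-4-one | Cc1c(OCc2ccccc2)c(CO)c2OC(C)(C)CC(=O)c2c1OCc1ccccc1
F2 | step 9 | 5,7-dihydroxy-2,2,6-trimethyl-8-[(2,4,6-trihydroxy-3-methylphenyl)methyl]chroman-4-one | Cc1c(O)cc(O)c(Cc2c(O)c(C)c(O)c3c2OC(C)(C)CC3=O)c1O
F3 | step 7 | (E)-1-[5,7-bis(benzyloxy)-2,2,6-trimethyl-4-oxochroman-8-yl]pent-1-en-3-one | CCC(=O)/C=C/c1c(OCc2ccccc2)c(C)c(OCc2ccccc2)c2c1OC(C)(C)CC2=O
F4 | step 4 | 2,4-bis(benzyloxy)-6-hydroxy-3-methylbenzaldehyde | O=Cc1c(O)cc(OCc2ccccc2)c(C)c1OCc1ccccc1
F5 | step 4 | 3,5-bis(benzyloxy)-2-(1-hydroxyethyl)-4-methylphenol (racemic) | CC(O)c1c(O)cc(OCc2ccccc2)c(C)c1OCc1ccccc1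
A1 | alternative 1 | 1-{2,4-bis(benzyloxy)-6-(methoxymethoxy)-3-methyl-5-[(2,4,6-tris(benzyloxy)-3-methyl-5-(2-methylpropanoyl)phenyl)methyl]phenyl}-3-methylbut-2-en-1-one | CC(C)=CC(=O)c1c(OCOC)c(Cc2c(OCc3ccccc3)c(C)c(OCc3ccccc3)c(C(=O)C(C)C)c2OCc2ccccc2)c(OCc2ccccc2)c(C)c1OCc1ccccc1
A2 | alternative 1 | 1-{2,4,6-tris(benzyloxy)-3-{[2,4-bis(benzyloxy)-5-iodo-6-(methoxymethoxy)-3-methylphenyl]methyl}-5-methylphenyl}-2-methylpropan-1-one | Ic1c(OCOC)c(Cc2c(OCc3ccccc3)c(C)c(OCc3ccccc3)c(C(=O)C(C)C)c2OCc2ccccc2)c(OCc2ccccc2)c(C)c1OCc1ccccc1
A3 | alternative 1 | 4,4,5,5-tetramethyl-2-(2-methylprop-1-en-1-yl)-1,3,2-dioxaborolane | CC(C)=CB1OC(C)(C)C(C)(C)O1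
A4 | alternative 2 | 7-acetoxy-8-{[2,6-diacetoxy-4-hydroxy-3-methyl-5-(2-methylpropanoyl)phenyl]methyl}-5-hydroxy-2,2,6-trimethylchroman-4-one | Cc1c(O)c(C(=O)C(C)C)c(OC(C)=O)c(Cc2c(OC(C)=O)c(C)c(O)c3c2OC(C)(C)CC3=O)c1OC(C)=O
A5 | alternative 2 | 7-acetoxy-8-{[2,6-diacetoxy-3-methyl-5-(2-methylpropanoyl)phenyl]methyl}-2,2,6-trimethylchroman-4-one | Cc1cc(C(=O)C(C)C)c(OC(C)=O)c(Cc2c(OC(C)=O)c(C)cc3c2OC(C)(C)CC3=O)c1OC(C)=O
A6 | alternative 3 | 1-{2,4,6-tris(benzyloxy)-3-{[4-ethoxy-2-hydroxy-5-methyl-6-(triisopropylsilyloxy)phenyl]methyl}-5-methylphenyl}-2-methylpropan-1-one | CCOc1cc(O)c(Cc2c(OCc3ccccc3)c(C)c(OCc3ccccc3)c(C(=O)C(C)C)c2OCc2ccccc2)c(O[Si](C(C)C)(C(C)C)C(C)C)c1C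
A7 | alternative 3 | 2-methyl-4-{[2,4,6-tris(benzyloxy)-3-methyl-5-(2-methylpropanoyl)phenyl]methyl}-3-(triisopropylsilyloxy)cyclobut-2-en-1-one (racemic) | CC1=C(O[Si](C(C)C)(C(C)C)C(C)C)C(Cc2c(OCc3ccccc3)c(C)c(OCc3ccccc3)c(C(=O)C(C)C)c2OCc2ccccc2)C1=O
A8 | alternative 3 | ethoxyethyne | CCOC#C
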